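**Plan**

1. Numbering and feature: ring carbons are C1 (CMe2), C2–C4, C5(Me)/C6 (epoxide), C7, C8, C9 (bears C12), C10 and C11 (OBz). In the 11-membered ring the quaternary C1 is bonded to the oxygen-bearing C11 and flanked by the C2–C3 ethano unit. This is a masked 2,2-dimethylhomoallyl carbinol, the product pattern of a γ,γ-dimethylallyl-metal adding to an aldehyde.
2. Cuts: C12 acid (from CH2OSi), O11 benzoate and C2–C3 (from the alkene) are adjusted first. Then C1–C11 is cut (ring to C3 allylic bromide plus C11 enal), then C2–C3 (isobutenyl Grignard), C8–C9 (Negishi sp3–sp2), C6–C7 and C5–Me (carboalumination/oxirane) and C10–C11 (acetylide/chloroformate).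
3. Forward: fragment C3–C8 (steps 1–2) and fragment C9–C12 (steps 3–4) are joined at C8–C9 (step 5). Epoxide (step 7), C1–C2 unit (step 9), enal and bromide (steps 10–12) follow. The only carbocycle closes in step 13, and benzoate, C2=C3 saturation and C12 oxidation finish the route (steps 14–18).
4. Stereochemistry: C5/C6 come from Shi epoxidation (D-fructose ketone) of the E-alkene made by syn-carboalumination. The 9,10 geometry comes from anti-hydroiodination and a retentive coupling. C11 is set by a chiral ligand on chromium in the ring closure.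
5. Abbreviations: TBS = tert-butyl(dimethyl)silyl, TBDPS = tert-butyl(diphenyl)silyl. Compounds 1 and 7 are catalogue silyl ethers of but-3-yn-1-ol and prop-2-yn-1-ol.

Key step: step 13

Assumption: L* is 1,8-bis[(4S)-4-isopropyl-4,5-dihydrooxazol-2-yl]-3,6-diphenyl-9H-carbazole; its sense of induction is to be fixed on a model prenylation of an acyclic enal, and the antipode that sends C1 to the Si face of the C11 aldehyde is the one meant.

Step 1
Reactants: 1 tert-butyl(but-3-yn-1-yloxy)dimethylsilane; 2 oxirane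
Product: 5 (3E)-6-[(TBS)oxy]-4-methylhex-3-en-1-ol, via alkenyldimethylalane 3 (not isolated), via lithium alkenylaluminate 4 (not isolated)
Conditions: AlMe3, Cp2ZrCl2 (cat.), CH2Cl2, 0 °C to rt; volatiles removed; n-BuLi, THF–hexane, –78 °C; oxirane, –78 °C to rt; aq. KNaC4H4O6
Reagents that add atoms: trimethylaluminium C[Al](C)C
Why: Negishi zirconium-catalysed carboalumination adds methyl and aluminium syn across the terminal alkyne with methyl on the internal carbon, and the derived alkenylaluminate opens oxirane with retention, so the C5=C6 alkene is formed E with C3–C8 in place.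

Step 2
Reactants: 5 (3E)-6-[(TBS)oxy]-4-methylhex-3-en-1-ol
Product: 6 tert-butyl{[(3E)-6-iodo-3-methylhex-3-en-1-yl]oxy}dimethylsilane
Conditions: I2, PPh3, imidazole, CH2Cl2, 0 °C to rt
Reagents that add atoms: iodine II
Why: Appel-type iodination displaces the alkoxyphosphonium by iodide at the primary carbon (SN2) and leaves the silyl ether and the alkene untouched.

Step 3
Reactants: 7 tert-butyl(diphenyl)(prop-2-yn-1-yloxy)silane
Product: 9 ethyl 4-[(TBDPS)oxy]but-2-ynoate, via lithium acetylide 8 (not isolated)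
Conditions: n-BuLi, THF, –78 °C; ClCO2Et, –78 °C to 0 °C
Reagents that add atoms: ethyl chloroformate CCOC(=O)Cl
Why: Deprotonation of the terminal alkyne and C-acylation of the lithium acetylide with a chloroformate is the standard alk-2-ynoate synthesis and brings in C11 at the ester level.

Step 4
Reactants: 9 ethyl 4-[(TBDPS)oxy]but-2-ynoate
Product: 10 ethyl (2Z)-4-[(TBDPS)oxy]-3-iodobut-2-enoate
Conditions: NaI, AcOH, 70 °C
Reagents that add atoms: sodium iodide [Na+].[I-]
Why: Conjugate hydroiodination of an ynoate proceeds by anti addition of H and I, so iodine (the future C8 position) ends cis to the ester; the diphenylsilyl ether withstands warm acetic acid.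

Step 5
Reactants: 6 tert-butyl{[(3E)-6-iodo-3-methylhex-3-en-1-yl]oxy}dimethylsilane; 10 ethyl (2Z)-4-[(TBDPS)oxy]-3-iodobut-2-enoate
Product: 12 ethyl (2E,6E)-9-[(TBS)oxy]-3-{[(TBDPS)oxy]methyl}-7-methylnona-2,6-dienoate, via alkylzinc iodide 11 (not isolated)
Conditions: Zn dust, LiCl, THF, 40 °C; then 10, PdCl2(dppf) (cat., dppf = 1,1'-bis(diphenylphosphino)ferrocene), THF, rt
Reagents that add atoms: none
Why: Negishi alkyl–alkenyl cross-coupling: LiCl-assisted zinc insertion gives an ester-tolerant primary alkylzinc that couples with the β-iodo enoate with retention of alkene geometry, so C8 ends cis to C11 and C12 trans, as in the target.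

Step 6
Reactants: 12 ethyl (2E,6E)-9-[(TBS)oxy]-3-{[(TBDPS)oxy]methyl}-7-methylnona-2,6-dienoate
Product: 13 ethyl (2E,6E)-3-{[(TBDPS)oxy]methyl}-9-hydroxy-7-methylnona-2,6-dienoate
Conditions: camphor-10-sulfonic acid (cat.), EtOH–CH2Cl2, 0 °C
Reagents that add atoms: none
Why: Acid-catalysed solvolytic desilylation removes the primary alkyl dimethylsilyl ether far faster than the diphenylsilyl ether, so only the C3 hydroxyl is freed.

Step 7
Reactants: 13 ethyl (2E,6E)-3-{[(TBDPS)oxy]methyl}-9-hydroxy-7-methylnona-2,6-dienoate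
Product: 14 ethyl (2E)-3-{[(TBDPS)oxy]methyl}-5-[(2R,3R)-3-(2-hydroxyethyl)-3-methyloxiran-2-yl]pent-2-enoate
Conditions: D-fructose-derived Shi ketone (1,2:4,5-di-O-isopropylidene-β-D-erythro-2,3-hexodiulo-2,6-pyranose, substoichiometric), Oxone (2KHSO5·KHSO4·K2SO4), K2CO3, Bu4NHSO4, MeCN–CH2(OMe)2 / aq. Na2B4O7 buffer pH 10.5, 0 °C
Reagents that add atoms: potassium peroxymonosulfate [K+].[O-]S(=O)(=O)OO
Why: Shi asymmetric epoxidation: the chiral dioxirane attacks the electron-rich E-trisubstituted C5=C6 alkene through the spiro transition state to give the (R,R)-epoxide, while the electron-poor enoate alkene is inert to this electrophilic oxidant.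

Step 8
Reactants: 14 ethyl (2E)-3-{[(TBDPS)oxy]methyl}-5-[(2R,3R)-3-(2-hydroxyethyl)-3-methyloxiran-2-yl]pent-2-enoate
Product: 15 ethyl (2E)-3-{[(TBDPS)oxy]methyl}-5-[(2R,3R)-3-methyl-3-(2-oxoethyl)oxiran-2-yl]pent-2-enoate
Conditions: Dess–Martin periodinane, NaHCO3, CH2Cl2, 0 °C to rt; crude aldehyde used at once
Reagents that add atoms: none
Why: Dess–Martin oxidation under bicarbonate buffering is neutral and fast, which suits the base- and acid-sensitive β,γ-epoxy aldehyde.

Step 9
Reactants: 15 ethyl (2E)-3-{[(TBDPS)oxy]methyl}-5-[(2R,3R)-3-methyl-3-(2-oxoethyl)oxiran-2-yl]pent-2-enoate; 16 (2-methylprop-1-en-1-yl)magnesium bromide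
Product: 17 ethyl (2E)-3-{[(TBDPS)oxy]methyl}-5-[(2R,3R)-3-(2-hydroxy-4-methylpent-3-en-1-yl)-3-methyloxiran-2-yl]pent-2-enoate (both carbinol epimers)
Conditions: 16 in THF, –78 °C, aldehyde added slowly to the reagent; sat. aq. NH4Cl at –78 °C
Reagents that add atoms: none
Why: Grignard 1,2-addition at –78 °C is much faster at the aldehyde than at the β,β-disubstituted enoate or the epoxide, and inverse addition at low temperature limits enolisation; the C3 carbinol forms as both epimers, which is harmless because C3 becomes sp2 in the ring closure.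

Step 10
Reactants: 17 ethyl (2E)-3-{[(TBDPS)oxy]methyl}-5-[(2R,3R)-3-(2-hydroxy-4-methylpent-3-en-1-yl)-3-methyloxiran-2-yl]pent-2-enoate
Product: 18 (2E)-3-{[(TBDPS)oxy]methyl}-5-[(2R,3R)-3-(2-hydroxy-4-methylpent-3-en-1-yl)-3-methyloxiran-2-yl]pent-2-en-1-ol
Conditions: i-Bu2AlH, CH2Cl2, –78 °C; aq. KNaC4H4O6
Reagents that add atoms: none
Why: i-Bu2AlH 1,2-reduction of the conjugated ester at –78 °C gives the allylic alcohol without conjugate reduction, and the trisubstituted epoxide is not opened at this temperature.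

Step 11
Reactants: 18 (2E)-3-{[(TBDPS)oxy]methyl}-5-[(2R,3R)-3-(2-hydroxy-4-methylpent-3-en-1-yl)-3-methyloxiran-2-yl]pent-2-en-1-ol
Product: 19 (2E)-3-{[(TBDPS)oxy]methyl}-5-[(2R,3R)-3-(2-hydroxy-4-methylpent-3-en-1-yl)-3-methyloxiran-2-yl]pent-2-enal
Conditions: TEMPO (cat.), PhI(OAc)2, CH2Cl2, 0 °C to rt
Reagents that add atoms: none
Why: Oxoammonium-catalysed (TEMPO/PhI(OAc)2) oxidation is selective for primary over secondary alcohols, so only the C11 allylic alcohol becomes the enal, without alkene isomerisation.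

Step 12
Reactants: 19 (2E)-3-{[(TBDPS)oxy]methyl}-5-[(2R,3R)-3-(2-hydroxy-4-methylpent-3-en-1-yl)-3-methyloxiran-2-yl]pent-2-enal
Product: 21 (2E)-5-[(2R,3R)-3-(2-bromo-4-methylpent-3-en-1-yl)-3-methyloxiran-2-yl]-3-{[(TBDPS)oxy]methyl}pent-2-enal (both C–Br epimers), via allylic mesylate 20 (not isolated)
Conditions: Ms2O, Et3N, THF, –40 °C; LiBr in THF, –40 °C to 0 °C; cold work-up, crude bromide used directly
Reagents that add atoms: lithium bromide [Li+].[Br-]
Why: Mesylation followed by in situ bromide displacement (SN2/SN2′) is the standard low-temperature route to labile allylic bromides; any allylic isomer or C3 epimer is acceptable, since all give the same allylchromium.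

Step 13
Reactants: 21 (2E)-5-[(2R,3R)-3-(2-bromo-4-methylpent-3-en-1-yl)-3-methyloxiran-2-yl]-3-{[(TBDPS)oxy]methyl}pent-2-enal
Product: 23 (1R,4E,6R,8E,11R)-4-{[(TBDPS)oxy]methyl}-7,7,11-trimethyl-12-oxabicyclo[9.1.0]dodeca-4,8-dien-6-ol, via allylchromium species 22 (not isolated)
Conditions: CrCl2 (excess), L*, i-Pr2NEt, THF, rt; then 21 in THF by syringe pump (high dilution), rt; aq. work-up, L* recovered
Reagents that add atoms: none
Why: Two equivalents of ligated divalent chromium reduce the C3–Br bond to an allylchromium of trivalent chromium that rests on the less substituted terminus C3 and adds to the C11 aldehyde through a six-membered chair transition state via its γ-carbon C1 (SE2′ allyl transfer), forming the C1–C11 bond, the quaternary carbon, the C11 carbinol and the C2=C3 alkene in one event. The closest known reaction is the Nozaki–Hiyama–Kishi allylation, precedented both as a macrocyclising allylic bromide–aldehyde closure in the presence of epoxides and as the γ-selective addition of γ,γ-dimethylallylchromium to aldehydes; combining the two in one ring closure is the untested part. The 11-membered carbocycle closes by 11-exo-trig attack on the carbonyl with allylic transposition, whereas bonding through C3 would need a 9-membered ring and runs against the γ-preference of allylchromium reagents. C11 is set by the chiral bis(oxazolinyl)carbazolide on chromium, which presents C1 to the Si face of the enal (reagent control over the distant epoxide) and so gives 11R. The step needs 1,2- over 1,4-addition, secured by the β,β-disubstituted enal and the oxophilic chromium reagent, and ring closure over oligomerisation, secured by slow addition at high dilution; epoxide, silyl ether and enal geometry are inert to organochromium reagents. Both C3 epimers and any tertiary allylic isomer of 21 converge on the same allylchromium, and the geometry of the transient C2=C3 alkene is immaterial because step 15 saturates it.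

Step 14
Reactants: 23 (1R,4E,6R,8E,11R)-4-{[(TBDPS)oxy]methyl}-7,7,11-trimethyl-12-oxabicyclo[9.1.0]dodeca-4,8-dien-6-ol
Product: 24 (1R,4E,6R,8E,11R)-4-{[(TBDPS)oxy]methyl}-7,7,11-trimethyl-12-oxabicyclo[9.1.0]dodeca-4,8-dien-6-yl benzoate
Conditions: BzCl, pyridine, DMAP (cat.), CH2Cl2, 0 °C to rt
Reagents that add atoms: benzoyl chloride O=C(Cl)c1ccccc1
Why: DMAP-catalysed acyl transfer (nucleophilic catalysis) benzoylates the neopentyl allylic alcohol with retention at C11.

Step 15
Reactants: 24 (1R,4E,6R,8E,11R)-4-{[(TBDPS)oxy]methyl}-7,7,11-trimethyl-12-oxabicyclo[9.1.0]dodeca-4,8-dien-6-yl benzoate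
Product: 25 (1R,4E,6R,11R)-4-{[(TBDPS)oxy]methyl}-7,7,11-trimethyl-12-oxabicyclo[9.1.0]dodec-4-en-6-yl benzoate
Conditions: 2-nitrobenzenesulfonylhydrazide (NBSH, excess, in portions), Et3N, CH2Cl2, rt
Reagents that add atoms: none
Why: Diimide reduction (concerted syn transfer of H2) depends strongly on substitution, so the disubstituted C2=C3 alkene is saturated while the trisubstituted C9=C10 alkene, the epoxide and the allylic benzoate, all at risk under catalytic hydrogenation, are left alone.

Step 16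
Reactants: 25 (1R,4E,6R,11R)-4-{[(TBDPS)oxy]methyl}-7,7,11-trimethyl-12-oxabicyclo[9.1.0]dodec-4-en-6-yl benzoate
Product: 26 (1R,4E,6R,11R)-4-(hydroxymethyl)-7,7,11-trimethyl-12-oxabicyclo[9.1.0]dodec-4-en-6-yl benzoate
Conditions: Bu4NF, AcOH, THF, 0 °C to rt
Reagents that add atoms: none
Why: Fluoride-mediated desilylation buffered with acetic acid cleaves the primary silyl ether; benzoyl migration from O11 to O12 is geometrically excluded because C11 and C12 are trans across the double bond.

Step 17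
Reactants: 26 (1R,4E,6R,11R)-4-(hydroxymethyl)-7,7,11-trimethyl-12-oxabicyclo[9.1.0]dodec-4-en-6-yl benzoate
Product: 27 (1R,4E,6R,11R)-4-formyl-7,7,11-trimethyl-12-oxabicyclo[9.1.0]dodec-4-en-6-yl benzoate
Conditions: MnO2 (activated, excess), CH2Cl2, rt
Reagents that add atoms: none
Why: MnO2 oxidises allylic alcohols selectively to enals under neutral heterogeneous conditions without alkene isomerisation.

Step 18
Reactants: 27 (1R,4E,6R,11R)-4-formyl-7,7,11-trimethyl-12-oxabicyclo[9.1.0]dodec-4-en-6-yl benzoate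
Product: 28 (1R,4E,6R,11R)-6-(benzoyloxy)-7,7,11-trimethyl-12-oxabicyclo[9.1.0]dodec-4-ene-4-carboxylic acid
Conditions: NaClO2, NaH2PO4, 2-methylbut-2-ene, t-BuOH–H2O, 0 °C to rt
Reagents that add atoms: sodium chlorite [Na+].[O-]Cl=O
Why: Pinnick oxidation converts the enal to the acid with hypochlorite scavenged by the alkene additive; the buffered medium leaves epoxide, benzoate and alkene geometry intact.

**Compound list**

1 | tert-butyl(but-3-yn-1-yloxy)dimethylsilane | C#CCCO[Si](C)(C)C(C)(C)C | starting material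
2 | oxirane | C1CO1 | starting material
3 | [(1E)-4-[(TBS)oxy]-2-methylbut-1-en-1-yl]dimethylalane | C[Al](C)/C=C(\C)CCO[Si](C)(C)C(C)(C)C | intermediate
4 | lithium butyl[(1E)-4-[(TBS)oxy]-2-methylbut-1-en-1-yl]dimethylaluminate | [Li+].CCCC[Al-](C)(C)/C=C(\C)CCO[Si](C)(C)C(C)(C)C | intermediate
5 | (3E)-6-[(TBS)oxy]-4-methylhex-3-en-1-ol | OCC/C=C(\C)CCO[Si](C)(C)C(C)(C)C | intermediate
6 | tert-butyl{[(3E)-6-iodo-3-methylhex-3-en-1-yl]oxy}dimethylsilane | ICC/C=C(\C)CCO[Si](C)(C)C(C)(C)C | intermediate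
7 | tert-butyl(diphenyl)(prop-2-yn-1-yloxy)silane | C#CCO[Si](c1ccccc1)(c1ccccc1)C(C)(C)C | starting material
8 | {3-[(TBDPS)oxy]prop-1-yn-1-yl}lithium | [Li]C#CCO[Si](c1ccccc1)(c1ccccc1)C(C)(C)C | intermediate
9 | ethyl 4-[(TBDPS)oxy]but-2-ynoate | CCOC(=O)C#CCO[Si](c1ccccc1)(c1ccccc1)C(C)(C)C | intermediate
10 | ethyl (2Z)-4-[(TBDPS)oxy]-3-iodobut-2-enoate | CCOC(=O)/C=C(\I)CO[Si](c1ccccc1)(c1ccccc1)C(C)(C)C | intermediate
11 | {(3E)-6-[(TBS)oxy]-4-methylhex-3-en-1-yl}zinc iodide | I[Zn]CC/C=C(\C)CCO[Si](C)(C)C(C)(C)C | intermediate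
12 | ethyl (2E,6E)-9-[(TBS)oxy]-3-{[(TBDPS)oxy]methyl}-7-methylnona-2,6-dienoate | CCOC(=O)/C=C(\CC/C=C(\C)CCO[Si](C)(C)C(C)(C)C)CO[Si](c1ccccc1)(c1ccccc1)C(C)(C)C | intermediate
13 | ethyl (2E,6E)-3-{[(TBDPS)oxy]methyl}-9-hydroxy-7-methylnona-2,6-dienoate | CCOC(=O)/C=C(\CC/C=C(\C)CCO)CO[Si](c1ccccc1)(c1ccccc1)C(C)(C)C | intermediate
14 | ethyl (2E)-3-{[(TBDPS)oxy]methyl}-5-[(2R,3R)-3-(2-hydroxyethyl)-3-methyloxiran-2-yl]pent-2-enoate | OCC[C@@]1(C)O[C@@H]1CC/C(CO[Si](c2ccccc2)(c2ccccc2)C(C)(C)C)=C\C(=O)OCC | intermediate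
15 | ethyl (2E)-3-{[(TBDPS)oxy]methyl}-5-[(2R,3R)-3-methyl-3-(2-oxoethyl)oxiran-2-yl]pent-2-enoate | O=CC[C@@]1(C)O[C@@H]1CC/C(CO[Si](c2ccccc2)(c2ccccc2)C(C)(C)C)=C\C(=O)OCC | intermediate
16 | (2-methylprop-1-en-1-yl)magnesium bromide | CC(C)=C[Mg]Br | starting material
17 | ethyl (2E)-3-{[(TBDPS)oxy]methyl}-5-[(2R,3R)-3-(2-hydroxy-4-methylpent-3-en-1-yl)-3-methyloxiran-2-yl]pent-2-enoate, carbinol epimers | CC(C)=CC(O)C[C@@]1(C)O[C@@H]1CC/C(CO[Si](c2ccccc2)(c2ccccc2)C(C)(C)C)=C\C(=O)OCC | intermediate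
18 | (2E)-3-{[(TBDPS)oxy]methyl}-5-[(2R,3R)-3-(2-hydroxy-4-methylpent-3-en-1-yl)-3-methyloxiran-2-yl]pent-2-en-1-ol | CC(C)=CC(O)C[C@@]1(C)O[C@@H]1CC/C(CO[Si](c2ccccc2)(c2ccccc2)C(C)(C)C)=C\CO | intermediate
19 | (2E)-3-{[(TBDPS)oxy]methyl}-5-[(2R,3R)-3-(2-hydroxy-4-methylpent-3-en-1-yl)-3-methyloxiran-2-yl]pent-2-enal | CC(C)=CC(O)C[C@@]1(C)O[C@@H]1CC/C(CO[Si](c2ccccc2)(c2ccccc2)C(C)(C)C)=C\C=O | intermediate
20 | (2E)-3-{[(TBDPS)oxy]methyl}-5-{(2R,3R)-3-[2-(methanesulfonyloxy)-4-methylpent-3-en-1-yl]-3-methyloxiran-2-yl}pent-2-enal | CC(C)=CC(OS(C)(=O)=O)C[C@@]1(C)O[C@@H]1CC/C(CO[Si](c2ccccc2)(c2ccccc2)C(C)(C)C)=C\C=O | intermediate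
21 | (2E)-5-[(2R,3R)-3-(2-bromo-4-methylpent-3-en-1-yl)-3-methyloxiran-2-yl]-3-{[(TBDPS)oxy]methyl}pent-2-enal, C–Br epimers | CC(C)=CC(Br)C[C@@]1(C)O[C@@H]1CC/C(CO[Si](c2ccccc2)(c2ccccc2)C(C)(C)C)=C\C=O | intermediate
22 | allylchromium species of trivalent chromium, chromium at C3 in place of bromine (drawn as the dichloride, chiral ligand omitted) | CC(C)=CC([Cr](Cl)Cl)C[C@@]1(C)O[C@@H]1CC/C(CO[Si](c2ccccc2)(c2ccccc2)C(C)(C)C)=C\C=O | intermediate
23 | (1R,4E,6R,8E,11R)-4-{[(TBDPS)oxy]methyl}-7,7,11-trimethyl-12-oxabicyclo[9.1.0]dodeca-4,8-dien-6-ol | CC1(C)/C=C/C[C@@]2(C)O[C@@H]2CC/C(CO[Si](c3ccccc3)(c3ccccc3)C(C)(C)C)=C\[C@H]1O | intermediate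
24 | (1R,4E,6R,8E,11R)-4-{[(TBDPS)oxy]methyl}-7,7,11-trimethyl-12-oxabicyclo[9.1.0]dodeca-4,8-dien-6-yl benzoate | CC1(C)/C=C/C[C@@]2(C)O[C@@H]2CC/C(CO[Si](c3ccccc3)(c3ccccc3)C(C)(C)C)=C\[C@H]1OC(=O)c1ccccc1 | intermediate
25 | (1R,4E,6R,11R)-4-{[(TBDPS)oxy]methyl}-7,7,11-trimethyl-12-oxabicyclo[9.1.0]dodec-4-en-6-yl benzoate | CC1(C)CCC[C@@]2(C)O[C@@H]2CC/C(CO[Si](c3ccccc3)(c3ccccc3)C(C)(C)C)=C\[C@H]1OC(=O)c1ccccc1 | intermediate
26 | (1R,4E,6R,11R)-4-(hydroxymethyl)-7,7,11-trimethyl-12-oxabicyclo[9.1.0]dodec-4-en-6-yl benzoate | CC1(C)CCC[C@@]2(C)O[C@@H]2CC/C(CO)=C\[C@H]1OC(=O)c1ccccc1 | intermediate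
27 | (1R,4E,6R,11R)-4-formyl-7,7,11-trimethyl-12-oxabicyclo[9.1.0]dodec-4-en-6-yl benzoate | CC1(C)CCC[C@@]2(C)O[C@@H]2CC/C(C=O)=C\[C@H]1OC(=O)c1ccccc1 | intermediate
28 | (1R,4E,6R,11R)-6-(benzoyloxy)-7,7,11-trimethyl-12-oxabicyclo[9.1.0]dodec-4-ene-4-carboxylic acid | CC1(C)CCC[C@@]2(C)O[C@@H]2CC/C(C(=O)O)=C\[C@H]1OC(=O)c1ccccc1 | target

Total step count: 18. Longest linear sequence: 16 steps (1, 2, 5–18, from compound 1).

**Steps most likely to fail**

Step 13. The bulky ligated chromium must override whatever facial bias the forming 11-membered ring has, so facial selectivity at C11 may be poor or mismatched, and the slower closure gives protonation and oligomerisation more room. Fallback: setting out from 21, the ring is closed with CrCl2 alone in THF at high dilution (the classical ligand-free protocol) to the C11-epimeric carbinols F1. These are oxidised with Dess–Martin periodinane/NaHCO3 to the macrocyclic enone F2. The ketone is then reduced by Corey–Bakshi–Shibata reduction with BH3·SMe2 and (S)-2-methyl-CBS-oxazaborolidine, the quaternary C1 side being taken as the large group. Stereocontrol is thereby moved from the C–C bond formation to a reagent-controlled hydride delivery, and the route is rejoined at 23.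

Step 12. The doubly activated secondary allylic mesylate and bromide may ionise, with elimination to a diene, or bromide may open the epoxide before the halide can be used. Fallback: setting out from 19, the C3 hydroxyl is phosphorylated with ClP(O)(OEt)2 and N-methylimidazole in CH2Cl2 at 0 °C to the allylic diethyl phosphate F3, a far less ionisable precursor that can be purified. F3 is cyclised with CrCl2/L* and LiI (cat.) in THF–DMPU, a known way to generate allylchromium reagents from allylic phosphates through a low stationary concentration of the allyl iodide. The route is rejoined directly at 23.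

Step 9. The basic Grignard reagent may deprotonate the β,γ-epoxy aldehyde at C4, after which the epoxide opens by β-elimination to a γ-hydroxy enal instead of undergoing carbonyl addition. Fallback: setting out from 15, the isobutenyl group is introduced by nickel-catalysed Nozaki–Hiyama–Kishi alkenylation with 1-iodo-2-methylprop-1-ene, CrCl2 (excess) and NiCl2 (cat.) in DMSO–THF at rt. This replaces the basic carbanion by a non-basic alkenylchromium nucleophile made in situ from the alkenyl halide and is known to spare enolisable aldehydes, epoxides and esters. It leads straight to 17 (no new compound, F0).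

**Further compounds**

F1 | step 13 | C11-epimeric mixture of 4-{[(TBDPS)oxy]methyl}-7,7,11-trimethyl-12-oxabicyclo[9.1.0]dodeca-4,8-dien-6-ol (1R,4E,8E,11R) | CC1(C)/C=C/C[C@@]2(C)O[C@@H]2CC/C(CO[Si](c3ccccc3)(c3ccccc3)C(C)(C)C)=C\C1O
F2 | step 13 | (1R,4E,8E,11R)-4-{[(TBDPS)oxy]methyl}-7,7,11-trimethyl-12-oxabicyclo[9.1.0]dodeca-4,8-dien-6-one | CC1(C)/C=C/C[C@@]2(C)O[C@@H]2CC/C(CO[Si](c3ccccc3)(c3ccccc3)C(C)(C)C)=C\C1=O
F3 | step 12 | diethyl 1-{(2R,3R)-3-[(3E)-3-{[(TBDPS)oxy]methyl}-5-oxopent-3-en-1-yl]-2-methyloxiran-2-yl}-4-methylpent-3-en-2-yl phosphate | CCOP(=O)(OCC)OC(C=C(C)C)C[C@@]1(C)O[C@@H]1CC/C(CO[Si](c2ccccc2)(c2ccccc2)C(C)(C)C)=C\C=O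
F0 | step 9 | none | none
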